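## Retrosynthetic overview

1. Target 22 is the C6 veratrate of diol 20, which comes from hydroxy ketone 19 by a reduction directed by the C4 hydroxyl. Locants are those of the target throughout: C1 = ring-fusion C–CH3, C2/C3 = CH2, C4 = C(OH)(iPr), C5 = ring-fusion CH, C6 = C–O, C7–C10 = CH2–C(CH3)=CH–CH2.
2. Key disconnection: the trans-fused hydroazulenone 18 comes from the cis-fused decalin 16 (ring A = C1–C2–C3–C4–C5–C6, ring B = C1–C6–C7–C8–C9–C10) by a 1,2-shift of C1 from C6 to C5. Ring A contracts to the cyclopentane C1–C5 while ring B expands to the cycloheptenone; the C1–C6 bond of 16 is not in the target.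
3. Enabling feature: the ring-fusion CH (C5) lies between the quaternary C1 and the two oxygenated carbons C4 and C6. This is a β-hydroxy ketone array O–C4–C5(H)–C6=O in which the C1–C5 bond is the retron of a semipinacol shift onto a leaving group at C5.
4. Ring A is the p-menthane ring of (S)-terpinen-4-ol (1): its six ring carbons become C1–C6, and its only stereocentre is C4 with hydroxyl and isopropyl already in place. C1, C6 and C5 are then set by substrate control (conjugate allylation, enolate alkylation and hydroxylation, hydride reduction).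
5. Order of ring formation: ring A (chiral pool) → ring B by ring-closing metathesis (6-6) → both final rings in the key step (5-7) → directed reduction and esterification.

Key step: step 10

Assumption: (S)-terpinen-4-ol is used in high enantiomeric purity (commercial material upgraded if necessary); no step touches its stereocentre, so the optical purity of 22 should be that of 1.

## Route

Step 1
Reactants: 1 (S)-terpinen-4-ol
Product: 2 triethylsilyl ether of 1
Conditions: Et3SiOTf, 2,6-lutidine, CH2Cl2, 0 °C
Reagents that add atoms: triethylsilyl trifluoromethanesulfonate, CC[Si](CC)(CC)OS(=O)(=O)C(F)(F)F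
Why: Silyl-triflate silylation of a hindered tertiary alcohol is reliable; the ether keeps the C4 oxygen out of steps 3 and 10 and, as a pseudoaxial group beside an equatorial isopropyl group, fixes the ring conformation used for later stereocontrol; no stereocentre is touched.

Step 2
Reactants: 2 triethylsilyl ether of 1
Product: 5 tertiary allylic alcohol (C1–OH, C5=C6), via hydroxy selenide 3 (not isolated), via selenoxide 4 (not isolated)
Conditions: N-(phenylseleno)phthalimide, H2O, camphorsulfonic acid (cat.), CH2Cl2, rt; then 30% H2O2, pyridine, 0 °C to rt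
Reagents that add atoms: water, O; N-(phenylseleno)phthalimide, O=C1N([Se]c2ccccc2)C(=O)c2ccccc12 (its PhSe group is present only in 3 and 4); hydrogen peroxide, OO (its oxygen is present only in 4)
Why: Markovnikov anti hydroxyselenenylation puts OH on the tertiary C1 and selenium on C6, and the selenoxide syn-elimination can only run toward C5 because C1 has no hydrogen, so the alkene is transposed to C5=C6; the configurations at C1 and C6 of 3–5 do not matter because C1 becomes trigonal in step 3.

Step 3
Reactants: 5 tertiary allylic alcohol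
Product: 6 (6R)-3-methyl-6-(propan-2-yl)-6-(triethylsilyloxy)cyclohex-2-en-1-one (C5 ketone, C1=C6)
Conditions: pyridinium chlorochromate [C5H5NH][CrO3Cl], 4 Å molecular sieves, CH2Cl2, rt
Reagents that add atoms: none
Why: Babler–Dauben oxidation (oxidative 1,3-transposition of a tertiary allylic alcohol) moves the oxygen from C1 to C5 and oxidises it to the ketone, giving the enone with the C1=C6 double bond; the silyl ether keeps the C4 oxygen out of the reaction.

Step 4
Reactants: 6 enone; 7 allyltrimethylsilane
Product: 8 5-allyl-5-methyl-2-(propan-2-yl)-2-(triethylsilyloxy)cyclohexan-1-one (allyl trans to the silyloxy group)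
Conditions: TiCl4, CH2Cl2, −78 °C
Reagents that add atoms: allyltrimethylsilane (7), C=CC[Si](C)(C)C
Why: Hosomi–Sakurai conjugate allylation of a β,β-disubstituted enone creates the quaternary C1; the allyl group should enter axially on the half-chair in which isopropyl is pseudoequatorial and the silyloxy group pseudoaxial, i.e. trans to the silyloxy group and cis to isopropyl, which sets C1 relative to C4.

Step 5
Reactants: 8 allyl ketone; 9 3-bromo-2-methylprop-1-ene
Product: 11 6-methallyl ketone, via lithium enolate 10 (not isolated)
Conditions: LiN(iPr)2, THF, −78 °C; then 9, DMPU, −78 to 0 °C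
Reagents that add atoms: 3-bromo-2-methylprop-1-ene (9), C=C(C)CBr; lithium diisopropylamide, [Li+].CC(C)[N-]C(C)C (its lithium is present only in 10)
Why: Enolate alkylation: C4 has no hydrogen, so the ketone can enolise only toward C6 and the allylic bromide alkylates there regiospecifically; the C6 configuration does not matter because C6 is re-enolised in step 6 (the equatorial epimer is drawn).

Step 6
Reactants: 11 6-methallyl ketone
Product: 13 tertiary α-hydroxy ketone (C6–OH cis to the C1 methyl group), via potassium enolate 12 (not isolated)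
Conditions: KN(SiMe3)2, THF, −78 to −40 °C; then 2-(phenylsulfonyl)-3-phenyloxaziridine, −78 °C; AcOH quench at −78 °C
Reagents that add atoms: 2-(phenylsulfonyl)-3-phenyloxaziridine, O=S(=O)(N1OC1c1ccccc1)c1ccccc1; potassium bis(trimethylsilyl)amide, [K+].C[Si](C)(C)[N-][Si](C)(C)C (its potassium is present only in 12)
Why: Enolate hydroxylation with an N-sulfonyloxaziridine: the tetrasubstituted enolate should take up oxygen axially at C6 on the face opposite the axial allyl group on C1, which places the new hydroxyl cis to the C1 methyl group and the C4 silyloxy group and leaves the methallyl group equatorial and cis to the allyl group.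

Step 7
Reactants: 13 tertiary α-hydroxy ketone
Product: 14 cis-fused bicyclic hydroxy ketone
Conditions: RuCl2(=CHPh)(PCy3)(H2IMes) (second-generation Grubbs catalyst, 5 mol %), CH2Cl2, 40 °C
Reagents that add atoms: none
Why: Ring-closing metathesis of the cis-disposed allyl (axial on C1) and methallyl (equatorial on C6) groups closes ring B as a cis-fused cyclohexene with the trisubstituted C8=C9 double bond; no stereocentre changes.

Step 8
Reactants: 14 bicyclic hydroxy ketone
Product: 15 cis-fused diol (C5–OH, C6–OH)
Conditions: NaBH4, MeOH–THF, 0 °C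
Reagents that add atoms: none
Why: Hydride reduction under Felkin–Anh control: hydride should add axially to the C5 carbonyl, anti to the two axial α C–O bonds at C4 and C6 (which also block the equatorial approach), giving the equatorial C5 hydroxyl cis to both neighbouring oxygens.

Step 9
Reactants: 15 diol
Product: 16 C5 methanesulfonate
Conditions: MeSO2Cl, Et3N, CH2Cl2, −10 °C
Reagents that add atoms: methanesulfonyl chloride, CS(=O)(=O)Cl
Why: Sulfonylation through sulfene is selective for the only secondary hydroxyl; the tertiary C6 hydroxyl and the silyl ether do not react, and the C5 configuration is retained.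

Step 10
Reactants: 16 C5 methanesulfonate
Product: 18 (3R,3aR,8aR)-6,8a-dimethyl-3-(propan-2-yl)-3-(triethylsilyloxy)-2,3,3a,5,8,8a-hexahydroazulen-4(1H)-one, via aluminium alkoxide 17 (not isolated)
Conditions: Et3Al (3 equiv), CH2Cl2, −78 to 0 °C
Reagents that add atoms: triethylaluminium, CC[Al](CC)CC (its Et2Al group is present only in 17)
Why: Et3Al turns the tertiary C6 hydroxyl into the aluminium alkoxide 17 and, as Lewis acid, loosens the C5 mesylate; the C1–C6 σ bond, which in the chair of ring A is antiperiplanar to the equatorial C5–O bond, then shifts from C6 to C5 while C6–O becomes the carbonyl. This is a semipinacol rearrangement of a 2-sulfonyloxy alcohol, whose closest precedents are the organoaluminium- and base-promoted pinacol-type rearrangements of diol monosulfonates, among them the conversion of decalin diol monosulfonates into hydroazulenones. Both rings of the product are closed by this single 1,2-alkyl shift: ring A (six-membered, C1–C6) contracts to the cyclopentane C1–C5 and ring B (six-membered) expands to the cycloheptenone, through one three-centre transition state in which C1 displaces the mesylate from the rear (formally a 3-exo-tet attack of the C1–C6 bond on C5). C5 is formed with inversion, which gives the trans ring fusion with H5 anti to the C1 methyl group, while the migrating C1 keeps its configuration and C4 is untouched, so both are controlled by 16. The step needs migration of C1 and of nothing else: the C4–C3 bond is also antiperiplanar to the leaving group but its oxygen is silylated and cannot push, the C6–C7 bond and the C6 alkoxide are gauche to the C5–O bond so that neither the other ring bond can migrate nor an epoxide can close, and the equatorial position of the mesylate is fixed by the cis ring fusion together with the equatorial isopropyl group.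

Step 11
Reactants: 18 silyloxy hydroazulenone
Product: 19 (3R,3aR,8aR)-3-hydroxy-6,8a-dimethyl-3-(propan-2-yl)-2,3,3a,5,8,8a-hexahydroazulen-4(1H)-one
Conditions: HF·pyridine, THF, 0 °C to rt
Reagents that add atoms: none
Why: Fluoride cleavage of the tertiary triethylsilyl ether under weakly acidic, non-basic conditions, chosen so that the β-hydroxy ketone neither undergoes retro-aldol cleavage nor epimerises at C5.

Step 12
Reactants: 19 β-hydroxy ketone
Product: 20 (3R,3aS,4S,8aR)-6,8a-dimethyl-3-(propan-2-yl)-1,2,3,3a,4,5,8,8a-octahydroazulene-3,4-diol (jaeschkeanadiol)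
Conditions: Me4N[BH(OAc)3], MeCN–AcOH, −20 °C to rt
Reagents that add atoms: none
Why: Evans–Saksena reduction: the borohydride exchanges an acetate for the tertiary C4 hydroxyl and delivers hydride intramolecularly to the face of the C6 carbonyl turned toward the C4 oxygen, giving the 1,3-anti diol with the C6 hydroxyl cis to H5, as in the target.

Step 13
Reactants: 20 jaeschkeanadiol; 21 3,4-dimethoxybenzoyl chloride
Product: 22 target, (3R,3aS,4S,8aR)-3-hydroxy-6,8a-dimethyl-3-(propan-2-yl)-1,2,3,3a,4,5,8,8a-octahydroazulen-4-yl 3,4-dimethoxybenzoate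
Conditions: 21, Et3N, DMAP (cat.), CH2Cl2, rt
Reagents that add atoms: 3,4-dimethoxybenzoyl chloride (21), COc1ccc(C(=O)Cl)cc1OC
Why: Acylation with an acid chloride under nucleophilic catalysis esterifies only the secondary C6 hydroxyl, the tertiary C4 hydroxyl flanked by isopropyl and the ring fusion being inert; no stereocentre is touched.

## Compound list

1 | (S)-terpinen-4-ol, (1S)-4-methyl-1-(propan-2-yl)cyclohex-3-en-1-ol | CC1=CC[C@](O)(C(C)C)CC1 | starting material
2 | triethyl{[(1S)-4-methyl-1-(propan-2-yl)cyclohex-3-en-1-yl]oxy}silane | CC1=CC[C@](O[Si](CC)(CC)CC)(C(C)C)CC1 | intermediate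
3 | hydroxy selenide (not isolated): 1-methyl-2-(phenylselanyl)-4-(propan-2-yl)-4-(triethylsilyloxy)cyclohexan-1-ol, OH and SePh trans; the adduct with selenium on the face remote from the silyloxy group is drawn, its diastereomer converges | C[C@]1(O)[C@H]([Se]c2ccccc2)C[C@](O[Si](CC)(CC)CC)(C(C)C)CC1 | intermediate
4 | selenoxide of 3 (not isolated; configuration at selenium undefined) | C[C@]1(O)[C@H]([Se](=O)c2ccccc2)C[C@](O[Si](CC)(CC)CC)(C(C)C)CC1 | intermediate
5 | 1-methyl-4-(propan-2-yl)-4-(triethylsilyloxy)cyclohex-2-en-1-ol; the epimer with OH cis to the silyloxy group is drawn, either epimer serves | C[C@]1(O)C=C[C@](O[Si](CC)(CC)CC)(C(C)C)CC1 | intermediate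
6 | (6R)-3-methyl-6-(propan-2-yl)-6-(triethylsilyloxy)cyclohex-2-en-1-one | CC1=CC(=O)[C@](O[Si](CC)(CC)CC)(C(C)C)CC1 | intermediate
7 | allyltrimethylsilane | C=CC[Si](C)(C)C | starting material
8 | 5-allyl-5-methyl-2-(propan-2-yl)-2-(triethylsilyloxy)cyclohexan-1-one, allyl trans to the silyloxy group and cis to isopropyl | C=CC[C@@]1(C)CC[C@@](O[Si](CC)(CC)CC)(C(C)C)C(=O)C1 | intermediate
9 | 3-bromo-2-methylprop-1-ene (methallyl bromide) | C=C(C)CBr | starting material
10 | lithium enolate of 8 (not isolated; C5–OLi, C5=C6) | [Li+].C=CC[C@@]1(C)CC[C@@](O[Si](CC)(CC)CC)(C(C)C)C([O-])=C1 | intermediate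
11 | 5-allyl-5-methyl-6-(2-methylprop-2-en-1-yl)-2-(propan-2-yl)-2-(triethylsilyloxy)cyclohexan-1-one; the epimer with methallyl cis to allyl is drawn | C=CC[C@@]1(C)CC[C@@](O[Si](CC)(CC)CC)(C(C)C)C(=O)[C@H]1CC(C)=C | intermediate
12 | potassium enolate of 11 (not isolated) | [K+].C=CC[C@@]1(C)CC[C@@](O[Si](CC)(CC)CC)(C(C)C)C([O-])=C1CC(C)=C | intermediate
13 | 5-allyl-6-hydroxy-5-methyl-6-(2-methylprop-2-en-1-yl)-2-(propan-2-yl)-2-(triethylsilyloxy)cyclohexan-1-one; 6-OH cis to the 5-methyl and the silyloxy group, methallyl cis to allyl | C=CC[C@@]1(C)CC[C@@](O[Si](CC)(CC)CC)(C(C)C)C(=O)[C@@]1(O)CC(C)=C | intermediate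
14 | cis-fused 8a-hydroxy-4a,7-dimethyl-2-(propan-2-yl)-2-(triethylsilyloxy)-3,4,4a,5,8,8a-hexahydronaphthalen-1(2H)-one; 8a-OH, 2-silyloxy and 4a-methyl on one face | C[C@]12CC[C@@](O[Si](CC)(CC)CC)(C(C)C)C(=O)[C@@]1(O)CC(C)=CC2 | intermediate
15 | cis-fused 4a,7-dimethyl-2-(propan-2-yl)-2-(triethylsilyloxy)-1,2,3,4,4a,5,8,8a-octahydronaphthalene-1,8a-diol; 1-OH, 8a-OH, 2-silyloxy and 4a-methyl all on one face | C[C@]12CC[C@@](O[Si](CC)(CC)CC)(C(C)C)[C@H](O)[C@@]1(O)CC(C)=CC2 | intermediate
16 | 1-O-methanesulfonate of 15 (secondary mesylate, equatorial on ring A) | C[C@]12CC[C@@](O[Si](CC)(CC)CC)(C(C)C)[C@H](OS(C)(=O)=O)[C@@]1(O)CC(C)=CC2 | intermediate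
17 | diethylaluminium 8a-alkoxide of 16 (not isolated) | C[C@]12CC[C@@](O[Si](CC)(CC)CC)(C(C)C)[C@H](OS(C)(=O)=O)[C@@]1(O[Al](CC)CC)CC(C)=CC2 | intermediate
18 | (3R,3aR,8aR)-6,8a-dimethyl-3-(propan-2-yl)-3-(triethylsilyloxy)-2,3,3a,5,8,8a-hexahydroazulen-4(1H)-one, trans-fused | O=C1CC(C)=CC[C@@]2(C)CC[C@@](O[Si](CC)(CC)CC)(C(C)C)[C@H]12 | intermediate
19 | (3R,3aR,8aR)-3-hydroxy-6,8a-dimethyl-3-(propan-2-yl)-2,3,3a,5,8,8a-hexahydroazulen-4(1H)-one | O=C1CC(C)=CC[C@@]2(C)CC[C@@](O)(C(C)C)[C@H]12 | intermediate
20 | (3R,3aS,4S,8aR)-6,8a-dimethyl-3-(propan-2-yl)-1,2,3,3a,4,5,8,8a-octahydroazulene-3,4-diol (jaeschkeanadiol) | O[C@H]1CC(C)=CC[C@@]2(C)CC[C@@](O)(C(C)C)[C@H]12 | intermediate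
21 | 3,4-dimethoxybenzoyl chloride | COc1ccc(C(=O)Cl)cc1OC | starting material
22 | (3R,3aS,4S,8aR)-3-hydroxy-6,8a-dimethyl-3-(propan-2-yl)-1,2,3,3a,4,5,8,8a-octahydroazulen-4-yl 3,4-dimethoxybenzoate | COc1ccc(C(=O)O[C@H]2CC(C)=CC[C@@]3(C)CC[C@@](O)(C(C)C)[C@H]23)cc1OC | target

## Step count and risks

Total step count: 13. Longest linear sequence: 13 steps (1 → 22).

Steps most likely to fail:

Step 6. What may go wrong: incomplete deprotonation of the hindered C6 methine, oxygen transfer to the wrong face of the enolate, or migration of the silyl group from the C4 oxygen to the new syn-axial C6 alkoxide. The fallback sets out from 11 and comes back at 19; it puts the C5 and C6 oxygens in together by a hydroxyl-directed syn-dihydroxylation, so it also bypasses the hydride reduction of step 8. Ketone 11 is converted with KN(SiMe3)2 and PhNTf2 into the enol triflate F1, which is reduced with Pd(OAc)2/PPh3, Bu3N and HCO2H to the triene F2 (C5=C6 alkene). Ring-closing metathesis with RuCl2(=CHPh)(PCy3)(H2IMes) gives the bicyclic diene F3, and Bu4NF removes the silyl group to give the dienol F4. OsO4·TMEDA, hydrogen-bonded to the C4 hydroxyl, should then deliver both new hydroxyls to the face of that hydroxyl and give the all-cis triol F5. Mesylation of the only secondary hydroxyl gives the triol monomesylate F6, and Et3Al triggers the same 1,2-shift. With both tertiary hydroxyls free, the fully substituted C1 should migrate in preference to the C3 methylene, and the product is hydroxy ketone 19.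

Step 10. What may go wrong: loss of the mesylate by ionisation or elimination without migration, Lewis-acid cleavage of the silyl ether (which would free a second oxygen able to drive the competing shift of C3), or a conformer of the bicycle in which the fusion bond is not antiperiplanar to the leaving group. The fallback sets out from 13 and comes back at 18; it runs the ring contraction on monocyclic ring A before ring B exists and then closes the seven-membered ring directly. Hydroxy ketone 13 is reduced with NaBH4 to the monocyclic diol F7 and mesylated to the monocyclic mesylate F8. Et3Al then moves C1 from C6 to C5 with the same stereochemical course and gives the cyclopentyl methallyl ketone F9. Ring-closing metathesis of its allyl and methallyl groups with RuCl2(=CHPh)(PCy3)(H2IMes) closes the cycloheptenone and gives 18.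

Step 4. What may go wrong: poor facial selectivity at C1 if the half-chair preference of the enone is weak, or loss of the silyl ether under TiCl4. The fallback sets out from 6 and comes back at 8; it delivers the allyl group intramolecularly by a sigmatropic shift. Allylmagnesium bromide adds 1,2 to the carbonyl of 6 from the face opposite the pseudoaxial silyloxy group and gives the tertiary bis-allylic alcohol F10. Its potassium alkoxide (KH, 18-crown-6, THF) should undergo an anionic oxy-Cope rearrangement that carries the allyl group suprafacially from C5 to C1, and protonation of the resulting enolate gives 8.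

## Further compounds

F1 | step 6 | enol triflate of 11 (C5–OTf, C5=C6) | C=CC[C@@]1(C)CC[C@@](O[Si](CC)(CC)CC)(C(C)C)C(OS(=O)(=O)C(F)(F)F)=C1CC(C)=C
F2 | step 6 | triene: 6-allyl-6-methyl-1-(2-methylprop-2-en-1-yl)-3-(propan-2-yl)-3-(triethylsilyloxy)cyclohex-1-ene | C=CC[C@@]1(C)CC[C@@](O[Si](CC)(CC)CC)(C(C)C)C=C1CC(C)=C
F3 | step 6 | bicyclic diene: 4a,7-dimethyl-2-(propan-2-yl)-2-(triethylsilyloxy)-2,3,4,4a,5,8-hexahydronaphthalene | C[C@]12CC[C@@](O[Si](CC)(CC)CC)(C(C)C)C=C1CC(C)=CC2
F4 | step 6 | dienol: 4a,7-dimethyl-2-(propan-2-yl)-2,3,4,4a,5,8-hexahydronaphthalen-2-ol | C[C@]12CC[C@@](O)(C(C)C)C=C1CC(C)=CC2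
F5 | step 6 | all-cis triol: 4a,7-dimethyl-2-(propan-2-yl)-1,2,3,4,4a,5,8,8a-octahydronaphthalene-1,2,8a-triol | C[C@]12CC[C@@](O)(C(C)C)[C@H](O)[C@@]1(O)CC(C)=CC2
F6 | step 6 | 1-O-methanesulfonate of F5 | C[C@]12CC[C@@](O)(C(C)C)[C@H](OS(C)(=O)=O)[C@@]1(O)CC(C)=CC2
F7 | step 10 | monocyclic diol: 3-allyl-3-methyl-2-(2-methylprop-2-en-1-yl)-6-(propan-2-yl)-6-(triethylsilyloxy)cyclohexane-1,2-diol, all oxygens cis | C=CC[C@@]1(C)CC[C@@](O[Si](CC)(CC)CC)(C(C)C)[C@H](O)[C@@]1(O)CC(C)=C
F8 | step 10 | 1-O-methanesulfonate of F7 | C=CC[C@@]1(C)CC[C@@](O[Si](CC)(CC)CC)(C(C)C)[C@H](OS(C)(=O)=O)[C@@]1(O)CC(C)=C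
F9 | step 10 | cyclopentyl ketone: 1-[2-allyl-2-methyl-5-(propan-2-yl)-5-(triethylsilyloxy)cyclopentyl]-3-methylbut-3-en-1-one, acyl group trans to allyl and cis to the silyloxy group | C=CC[C@@]1(C)CC[C@@](O[Si](CC)(CC)CC)(C(C)C)[C@@H]1C(=O)CC(C)=C
F10 | step 4 | 1-allyl-3-methyl-6-(propan-2-yl)-6-(triethylsilyloxy)cyclohex-2-en-1-ol, allyl trans to the silyloxy group | CC1=C[C@](O)(CC=C)[C@](O[Si](CC)(CC)CC)(C(C)C)CC1
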